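# Synthesis proposal for CNP0121765.1 (compound 24)

## The problem

Compound 24 joins an aristolane sesquiterpene to the A-ring of a 2′-hydroxy-4-methoxychalcone. Rings A (C1–C5, C10) and B (C5–C10) form a cis-decalin whose fusion carbons C5 (methyl) and C10 (aryl ether oxygen) are vicinal quaternary centres. C1 and C10 are bridged by two aryl atoms (C5′, C6′–O) into a dihydrobenzofuran, and ring B carries a gem-dimethylcyclopropane on C6–C7 and a 1,2-dione at C8/C9.

There are six stereocentres (C1, C4, C5, C6, C7, C10). C4 must be set absolutely, C5 can follow from C4 by enolate chemistry, C5 fixes C10 in any closure through a short tether, and C5/C10 fix C1. The cyclopropane lies on the concave face of the cis-fused system, anti to both angular substituents, so it cannot be left to reagent approach.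

Fragile features are the 1,2-dione (base), the cyclopropyl ketone (acid, hydrogenolysis) and the chalcone enone with its chelated phenol (hydrogenation, dipoles, flavanone closure). In every intermediate where C9 is still CH2, the C10 aryl ether is β to the C8 ketone and can leave as an acyl-stabilised phenoxide. The aryl methyl ketone that becomes the chalcone also competes in enolate and SeO2 chemistry, which dictates the order of the last steps.

A short entry is possible because C10 is at once the oxygen-bearing 2-carbon of a benzofuran (C1 being its 3-carbon, both in ring A beside quaternary C5) and the neighbour of C9, the carbon α to the C8 carbonyl of ring B. The C9–C10 bond therefore joins an enol ether terminus to an electron-rich heteroarene carbon, the pairing an oxidative radical-cation coupling can make.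

## Retrosynthesis

**24 ⇒ 23 ⇒ 22 (C2′–O protecting group; C9=O).** The phenol is unmasked last from MOM ether 23. The C9 carbonyl of 23 is traced to the methylene of ketone 22. This oxidation is placed after chalcone formation because 22 then has a single enolisable position, so SeO2 cannot attack an aryl methyl ketone. The forward reaction has to oxidise a neopentyl α-methylene without ionising the C10 ether.

**22 ⇒ 21 ⇒ 18 + 19 (chalcone Cα=Cβ).** The enone is cut by a Claisen–Schmidt disconnection to aryl methyl ketone 18 and 4-methoxybenzaldehyde 19. The condensation is run while C8 is a carbinol (18 → 21) and the ketone is restored afterwards (21 → 22). Hydroxide on a C8 ketone with C9H2 would expel the C10 aryloxide, whereas a β-aryloxy alcohol is inert. The chalcone must also come after all hydrogenation and carbenoid chemistry.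

**18 ⇒ 17 ⇒ 16 (C6–C11 and C7–C11).** The cyclopropane is removed to allylic alcohol 17 and that to enone 16. An undirected reagent (diazoalkane, sulfur ylide) on 16 would attack the convex β-face and give the C6,C7-diastereomer. Reducing 16 from the convex face places the C8 hydroxyl on the concave α-face, where it can deliver an isopropylidene zinc carbenoid to the required side. The price is one redox pair, which is the same pair that protects the ketone during chalcone formation.

**16 ⇒ 15 ⇒ 14 ⇒ 13 (C6=C7; C8=O; C1–H).** The enone comes from ketone 15 by dehydrogenation, which can only go toward C6–C7 because C10 has no hydrogen. Ketone 15 comes from ketal 14, and 14 from styrene 13 by adding hydrogen across C1=C2. The hydrogenation must give the cis-fused dihydrobenzofuran. A radical (hydrogen-atom-transfer) reduction is chosen because its second hydrogen transfer is governed by the syn-axial C5 methyl and by product stability.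

**13 ⇒ 12 (C9–C10, ring B).** This is the strategic cut. It removes ring B and the quaternary C10 stereocentre and leads to an aromatic tetrahydrodibenzofuran 12 that carries only the C4/C5 stereodiad and a 3-methoxybut-3-enyl chain. Neighbouring cuts (C5–C6, C7–C8) would not use the latent enol ether/heteroarene polarity and would leave C10 to be made separately. The forward reaction must bond C9 to the substituted furan carbon, not to C1, and must stop before the product styrene is oxidised.

**12 ⇒ 11 ⇒ 6 + 9 (enol ether; C1–C5′ and C10–O).** The enol ether is made from ketal 11. The benzofuran is cut at the aryl–C1 bond and the C10–O bond to ketone 6 and bromophenol 9 (α-arylation, then cyclodehydration). Ketone 6 can enolise only toward C1, so the regiochemistry is fixed. The forward reaction must tolerate a hindered, electron-rich bromide that carries its own methyl ketone.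

**9 ⇒ 8 ⇒ 7.** Bromide 9 comes from mono-MOM ether 8 and that from symmetrical 2′,6′-dihydroxy-4′-methoxyacetophenone 7. The free chelated hydroxyl of 8 directs bromination to its ortho position and later becomes the furan oxygen.

**6 ⇒ 5 ⇒ 3 + 4 ⇒ 1.** Ketal 6 comes from diketone 5, the Mukaiyama–Michael adduct of silyl enol ether 3 and but-3-en-2-one 4. Compound 3 arises from 2-methylcyclohex-2-enone 1 by catalytic asymmetric conjugate methylation, the only step that needs an external chiral source.

## Roads not taken

**Alternative 1: oxa-di-π-methane ring contraction.**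
- Cut: C7–C8 and C6–C11, back to the 2,2-dimethylcyclohept-3-enone A1.
- Forward step: triplet-sensitised irradiation shifts the acyl carbon C8 from C11 to C7 and bonds C11 to C6, giving cyclopropyl ketone A2.
- Merit: ring B and the cyclopropane are made together in a unimolecular step, so no external reagent needs access to the concave face. This is the weakest point of any late cyclopropanation, and here this road is better than the chosen one.
- Weak points: A1 needs a seven-membered β,γ-enone with a quaternary α-carbon fused to the dihydrobenzofuran, which is no easier to assemble than ring B itself. The o-acylphenol chromophore is an energy sink under sensitisation, and 1,3-acyl shift competes. The face on which C11 ends up relative to the C5 methyl is left to the conformation of the excited seven-membered ring. A2 still needs C9 oxidation and chalcone formation on a base-labile β-aryloxy ketone.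
- Comparison: the chosen plan sets against it a ring closure from an aromatic, easily made precursor (12) and a directed, ground-state cyclopropanation (17 → 18).

**Alternative 2: tethered o-quinone Diels–Alder.**
- Cut: C1–C10 and C4–C5.
- Forward step: Ag2O oxidation of catechol A3 gives o-quinone A4, whose C5=C10 bond adds across the pentadienyl chain to give enedione A5.
- Merits: one step forms ring A and the dihydrofuran with four stereocentres in a fixed relative sense. It also delivers the 8,9-dione directly, so the labile β-aryloxy ketone stage and the C9 oxidation of the chosen route never arise. In oxidation-state economy this road is clearly better.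
- Weak points: A4 is achiral, so absolute configuration would require an enantioselective intramolecular cycloaddition of an o-quinone, for which there is no reliable basis. The dienophile is the tetrasubstituted, donor-substituted double bond of a quinone that prefers to act as a diene or heterodiene and to dimerise. The hindered diaryl ether A3 is itself a problem. A5 still needs C2=C3 reduction and a cyclopropanation on the concave face of an ene-dione that is sensitive to diazoalkanes.
- Comparison: the chosen plan sets against it secure enantiocontrol from one catalytic step and C–C/C–O bond formation to the arene by Pd chemistry.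

**Alternative 3: acetylcyclopropene Michael–aldol annulation.**
- Cut: C5–C6 and C9–C10.
- Forward step: under amine base the enol of dione A6 adds through C5 to acetylcyclopropene A7, and the methyl ketone enolate closes onto the C10 carbonyl to give hydroxy diketone A8.
- Merits: convergent, and the gem-dimethylcyclopropane arrives intact, so the late face-selective cyclopropanation of the chosen route is avoided. In this respect it is as good or better.
- Weak points: A7 is a strained, self-reactive acceptor. The facial course of the Michael step relative to C4 is unproven. The hardest bonds are left for later: A8 offers a tertiary alcohol flanked by a quaternary carbon for aryl ether formation and a ketone at C1 for arylation. Any benzofuran-type annulation there would tend to dehydrate across C1–C10, and the tertiary alkyl aryl ether has no dependable method.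
- Comparison: the chosen plan has both aryl bonds in place before ring B is made and uses the aromatic furan as the reactive partner.

Key step: step 8

Remarks on the chemistry:
- Atom numbers C1–C11 are those of the aristolane skeleton (C10 = oxygen-bearing fusion carbon, C5 = methyl-bearing fusion carbon, C11 = CMe2). Primed numbers are those of the chalcone A-ring (C1′ acyl, C2′ OH/OMOM, C4′ OMe, C5′ bonded to C1, C6′ bonded to the ring oxygen). β is the face of the C5 methyl.
- The CIP labels of C5 and C10 change along the route without any bond at these centres being touched, because the priorities of their neighbours change.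
- 2,2-Diiodopropane (and 2-diazopropane in one fallback) would be prepared from acetone hydrazone and are counted as reagents.

## Route

Step 1
Reactants: 1 2-methylcyclohex-2-en-1-one
Product: 3 {[(3R)-2,3-dimethylcyclohex-1-en-1-yl]oxy}trimethylsilane, via dimethylaluminium enolate 2 (not isolated)
Conditions: Me3Al, CuTC (C5H3CuO2S, 2 mol%), BINOL-derived phosphoramidite ligand with a bis(1-phenylethyl)amino group (enantiomer that gives 3R), Et2O, −30 °C; then TMSOTf, THF, −30 to 0 °C
Reagents that add atoms: trimethylaluminium C[Al](C)C; trimethylsilyl trifluoromethanesulfonate C[Si](C)(C)OS(=O)(=O)C(F)(F)F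
Why: Copper-catalysed asymmetric conjugate addition of a methylaluminium reagent to an α-substituted cyclic enone; the chiral phosphoramidite selects the enone face and sets the methyl-bearing centre (3R, the future C4), and O-silylation freezes the regiodefined enolate.

Step 2
Reactants: 3 {[(3R)-2,3-dimethylcyclohex-1-en-1-yl]oxy}trimethylsilane; 4 but-3-en-2-one
Product: 5 (2S,3R)-2,3-dimethyl-2-(3-oxobutyl)cyclohexan-1-one
Conditions: BF3·OEt2, i-PrOH, CH2Cl2, −78 °C
Reagents that add atoms: none
Why: Mukaiyama–Michael addition of the tetrasubstituted silyl enol ether to the BF3-activated enone; the electrophile approaches axially and anti to the adjacent pseudoaxial C3 methyl, so the two methyls end cis and the quaternary centre (future C5) is 2S.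

Step 3
Reactants: 5 (2S,3R)-2,3-dimethyl-2-(3-oxobutyl)cyclohexan-1-one
Product: 6 (2S,3R)-2-(3,3-dimethoxybutyl)-2,3-dimethylcyclohexan-1-one
Conditions: HC(OMe)3, MeOH, PPTS (cat.), rt
Reagents that add atoms: trimethyl orthoformate COC(OC)OC; methanol CO
Why: Acid-catalysed ketalisation with orthoformate as water scavenger; the unhindered methyl ketone reacts far faster than the ring ketone next to the quaternary carbon, and the mild acid at room temperature should not trigger the intramolecular aldol.

Step 4
Reactants: 7 1-(2,6-dihydroxy-4-methoxyphenyl)ethan-1-one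
Product: 8 1-[2-hydroxy-4-methoxy-6-(methoxymethoxy)phenyl]ethan-1-one
Conditions: MOMCl (1.1 equiv), K2CO3, acetone, 0 °C to rt
Reagents that add atoms: chloromethyl methyl ether COCCl
Why: Williamson-type O-alkylation of one of two equivalent phenols; after the first etherification the remaining hydroxyl is chelated to the acetyl group and resists a second alkylation.

Step 5
Reactants: 8 1-[2-hydroxy-4-methoxy-6-(methoxymethoxy)phenyl]ethan-1-one
Product: 9 1-[3-bromo-2-hydroxy-4-methoxy-6-(methoxymethoxy)phenyl]ethan-1-one
Conditions: NBS, MeCN, 0 °C
Reagents that add atoms: N-bromosuccinimide O=C1CCC(=O)N1Br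
Why: Electrophilic aromatic bromination at C3′, ortho to the free chelated hydroxyl and next to the 4′-methoxy group, the position usually halogenated in 2-hydroxy-4,6-dialkoxyacetophenones; bromine thus sits beside the oxygen that becomes the furan oxygen.

Step 6
Reactants: 6 (2S,3R)-2-(3,3-dimethoxybutyl)-2,3-dimethylcyclohexan-1-one; 9 1-[3-bromo-2-hydroxy-4-methoxy-6-(methoxymethoxy)phenyl]ethan-1-one
Product: 11 1-[(6S,7R)-6-(3,3-dimethoxybutyl)-1-methoxy-3-(methoxymethoxy)-6,7-dimethyl-6,7,8,9-tetrahydrodibenzo[b,d]furan-4-yl]ethan-1-one, via α-aryl ketone 10 (not isolated)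
Conditions: Pd2(dba)3, rac-2-(di-tert-butylphosphino)-1,1′-binaphthyl, NaOtBu (2.5 equiv), toluene, 80 °C; aq. NH4Cl; then PPTS, HC(OMe)3, MeOH, 50 °C
Reagents that add atoms: none
Why: Pd-catalysed α-arylation of the ketone enolate with the o-bromophenol, then acid-catalysed cyclodehydration (hemiketal, loss of water) to the aromatic furan; 6 can enolise only toward C1, the acetyl group of 9 is deactivated toward enolisation by the adjacent phenoxide, and orthoformate keeps the side-chain ketal intact.

Step 7
Reactants: 11 1-[(6S,7R)-6-(3,3-dimethoxybutyl)-1-methoxy-3-(methoxymethoxy)-6,7-dimethyl-6,7,8,9-tetrahydrodibenzo[b,d]furan-4-yl]ethan-1-one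
Product: 12 1-[(6S,7R)-1-methoxy-6-(3-methoxybut-3-en-1-yl)-3-(methoxymethoxy)-6,7-dimethyl-6,7,8,9-tetrahydrodibenzo[b,d]furan-4-yl]ethan-1-one
Conditions: TMSOTf (1.2 equiv), i-Pr2NEt, CH2Cl2, −78 to −20 °C; aq. NaHCO3
Reagents that add atoms: none
Why: Silyl-triflate-mediated ketal-to-enol-ether elimination: TMSOTf ionises the ketal to the oxocarbenium ion and the hindered amine removes a proton from the methyl group, the less hindered site, to give the 1,1-disubstituted enol ether; at low temperature the formaldehyde acetal (MOM) ionises far more slowly than the ketone ketal, and any O-silylation of the aryl ketone is reversed on bicarbonate work-up.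

Step 8
Reactants: 12 1-[(6S,7R)-1-methoxy-6-(3-methoxybut-3-en-1-yl)-3-(methoxymethoxy)-6,7-dimethyl-6,7,8,9-tetrahydrodibenzo[b,d]furan-4-yl]ethan-1-one
Product: 13 tetracyclic C8 dimethyl ketal with C1=C2 (4R,5S,10R)
Conditions: reticulated vitreous carbon anode, carbon rod cathode, undivided cell, constant current (8 mA, 2.0–2.2 F/mol), 0.1 M LiClO4, MeOH/CH2Cl2 (1:4), 2,6-lutidine, rt
Reagents that add atoms: methanol CO
Why: Proposed new method: anodic oxidation removes one electron from the enol ether (or the trioxygenated benzofuran) and the radical cation closes by bonding the terminal enol ether carbon C9 to C10, the benzofuran 2-carbon that carries the tether, which reverses the normal nucleophilic polarity of C9; the closest known reaction type is the anodic coupling of enol ether radical cations with furans and electron-rich arenes, here extended to dearomatising attack on a fully substituted benzofuran carbon. A second electron is lost, the oxocarbenium ion at C8 is captured by methanol as the dimethyl ketal, and the benzylic cation at C1, stabilised by the ortho and para oxygens of the arene, loses a proton from C2 to 2,6-lutidine to give C1=C2. Ring B closes in the 6-exo mode with respect to the C10=C1 bond; bonding to C1 instead would need a seven-membered ring and is not expected. The new C10 stereocentre is fixed by C5: the three-atom tether leaves C5 on the face opposite its methyl group and can reach only that face of the planar benzofuran, so C9 and C6 end cis and the ether oxygen ends cis to the C5 methyl (10R in 13). The step needs chemoselectivity for 12 over the newly formed styrene, which is helped by stopping at 2.0–2.2 F/mol and by the electron-withdrawing acetyl group on the arene, and it needs proton loss instead of methanol capture at C1, which the hindered base and the crowded tertiary cation favour.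

Step 9
Reactants: 13 tetracyclic C8 dimethyl ketal with C1=C2 (4R,5S,10R)
Product: 14 saturated tetracyclic C8 dimethyl ketal (1R,4R,5S,10S)
Conditions: Mn(dpm)3 (cat.), PhSiH3, t-BuOOH, i-PrOH, rt, Ar
Reagents that add atoms: none
Why: Metal-hydride hydrogen-atom-transfer hydrogenation: H• adds to C2 to give the tertiary benzylic C1 radical, which takes the second hydrogen on the face away from the syn-axial C5 methyl; this is also the only unstrained (cis) fusion of the dihydrobenzofuran, so C1 is set (R) under both kinetic and thermodynamic bias, and the ketal, MOM ether and hindered aryl ketone are inert.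

Step 10
Reactants: 14 saturated tetracyclic C8 dimethyl ketal (1R,4R,5S,10S)
Product: 15 tetracyclic C8 ketone (1R,4R,5S,10S)
Conditions: PPTS, acetone/H2O (10:1), 40 °C
Reagents that add atoms: water O
Why: Acid-catalysed ketal hydrolysis through the C8 oxocarbenium ion; PPTS is too weak to cleave the aryl MOM ether or to ionise the C10 ether, and no base touches the β-aryloxy ketone.

Step 11
Reactants: 15 tetracyclic C8 ketone (1R,4R,5S,10S)
Product: 16 tetracyclic C6=C7 enone (1R,4R,5R,10S)
Conditions: IBX, 4-methoxypyridine N-oxide, DMSO, rt
Reagents that add atoms: none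
Why: IBX dehydrogenation of a ketone through its enol; C10 has no hydrogen, so only C6–C7 can be desaturated, the aryl methyl ketone has no β-hydrogen, and the neutral conditions spare the base-labile β-aryloxy ketone.

Step 12
Reactants: 16 tetracyclic C6=C7 enone (1R,4R,5R,10S)
Product: 17 8α-allylic alcohol (1R,4R,5R,8R,10S)
Conditions: NaBH4, CeCl3·7H2O, MeOH, −78 °C
Reagents that add atoms: none
Why: Luche 1,2-reduction; ring A should sit in the chair that keeps the C1–aryl bond equatorial, in which the C10–C1 bond is axial on ring B and screens the α-face of C8, so hydride enters from the convex β-face and leaves the hydroxyl α (8R); the hindered aryl ketone is not reduced at −78 °C.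

Step 13
Reactants: 17 8α-allylic alcohol (1R,4R,5R,8R,10S)
Product: 18 cyclopropyl carbinol (1R,4R,5R,6S,7R,8R,10S)
Conditions: Et2Zn, 2,2-diiodopropane, CH2Cl2, −10 °C to rt
Reagents that add atoms: 2,2-diiodopropane CC(C)(I)I
Why: Hydroxyl-directed Simmons–Smith-type cyclopropanation with the isopropylidene zinc carbenoid: the C8 oxygen binds zinc on the α-face and CMe2 is delivered syn to it, which sets C6 (S) and C7 (R) on the face anti to the C5 methyl, the face an undirected reagent would avoid.

Step 14
Reactants: 18 cyclopropyl carbinol (1R,4R,5R,6S,7R,8R,10S); 19 4-methoxybenzaldehyde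
Product: 21 MOM-protected chalcone carbinol (1R,4R,5R,6S,7R,8R,10S), via aldol adduct 20 (not isolated)
Conditions: KOH, EtOH, rt
Reagents that add atoms: none
Why: Claisen–Schmidt condensation: the aryl methyl ketone is the only enolisable carbonyl, its enolate adds to the aldehyde and E1cB loss of water gives the E-enone; with C8 at the alcohol level there is no ketone from which the C10 aryl ether could be eliminated.

Step 15
Reactants: 21 MOM-protected chalcone carbinol (1R,4R,5R,6S,7R,8R,10S)
Product: 22 MOM-protected chalcone C8 ketone (1R,4R,5R,6S,7R,10S)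
Conditions: Dess–Martin periodinane, NaHCO3, CH2Cl2, 0 °C to rt
Reagents that add atoms: none
Why: Dess–Martin oxidation of the secondary cyclopropyl carbinol under buffered, non-basic conditions; enone, MOM ether and cyclopropane are untouched.

Step 16
Reactants: 22 MOM-protected chalcone C8 ketone (1R,4R,5R,6S,7R,10S)
Product: 23 MOM-protected 8,9-dione (1R,4R,5R,6S,7R,10S)
Conditions: SeO2, 1,4-dioxane, H2O (2%), 90 °C
Reagents that add atoms: selenium dioxide O=[Se]=O
Why: Riley oxidation: C9 is the only enolisable α-position of 22 (C7–H is a cyclopropane C–H, the chalcone ketone has no α-CH), so SeO2 converts C9H2 into the carbonyl; once C9 is oxidised the C10 ether can no longer be lost by β-elimination.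

Step 17
Reactants: 23 MOM-protected 8,9-dione (1R,4R,5R,6S,7R,10S)
Product: 24 CNP0121765.1 (1R,4R,5R,6S,7R,10S)
Conditions: HCl (3 M aq.), THF, 40 °C
Reagents that add atoms: none
Why: Acid hydrolysis of the aryl MOM acetal, assisted by the ortho carbonyl; the freed phenol is held by a hydrogen bond to the chalcone carbonyl, and dilute acid at 40 °C should spare the dione and the cyclopropane.

## Compound list

1 | 2-methylcyclohex-2-en-1-one | CC1=CCCCC1=O | starting material
2 | dimethylaluminium (3R)-2,3-dimethylcyclohex-1-en-1-olate | C[C@@H]1CCCC(O[Al](C)C)=C1C | intermediate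
3 | {[(3R)-2,3-dimethylcyclohex-1-en-1-yl]oxy}trimethylsilane | C[C@@H]1CCCC(O[Si](C)(C)C)=C1C | intermediate
4 | but-3-en-2-one | CC(=O)C=C | starting material
5 | (2S,3R)-2,3-dimethyl-2-(3-oxobutyl)cyclohexan-1-one | CC(=O)CC[C@@]1(C)[C@H](C)CCCC1=O | intermediate
6 | (2S,3R)-2-(3,3-dimethoxybutyl)-2,3-dimethylcyclohexan-1-one | COC(C)(OC)CC[C@@]1(C)[C@H](C)CCCC1=O | intermediate
7 | 1-(2,6-dihydroxy-4-methoxyphenyl)ethan-1-one | CC(=O)c1c(O)cc(OC)cc1O | starting material
8 | 1-[2-hydroxy-4-methoxy-6-(methoxymethoxy)phenyl]ethan-1-one | CC(=O)c1c(O)cc(OC)cc1OCOC | intermediate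
9 | 1-[3-bromo-2-hydroxy-4-methoxy-6-(methoxymethoxy)phenyl]ethan-1-one | CC(=O)c1c(O)c(Br)c(OC)cc1OCOC | intermediate
10 | (2S,3R)-6-[3-acetyl-2-hydroxy-6-methoxy-4-(methoxymethoxy)phenyl]-2-(3,3-dimethoxybutyl)-2,3-dimethylcyclohexan-1-one (both C6 epimers) | COC(C)(OC)CC[C@@]1(C)[C@H](C)CCC(c2c(O)c(C(C)=O)c(OCOC)cc2OC)C1=O | intermediate
11 | 1-[(6S,7R)-6-(3,3-dimethoxybutyl)-1-methoxy-3-(methoxymethoxy)-6,7-dimethyl-6,7,8,9-tetrahydrodibenzo[b,d]furan-4-yl]ethan-1-one | CC(=O)c1c(OCOC)cc(OC)c2c1oc1c2CC[C@@H](C)[C@]1(C)CCC(C)(OC)OC | intermediate
12 | 1-[(6S,7R)-1-methoxy-6-(3-methoxybut-3-en-1-yl)-3-(methoxymethoxy)-6,7-dimethyl-6,7,8,9-tetrahydrodibenzo[b,d]furan-4-yl]ethan-1-one | CC(=O)c1c(OCOC)cc(OC)c2c1oc1c2CC[C@@H](C)[C@]1(C)CCC(=C)OC | intermediate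
13 | tetracyclic dimethyl ketal (4R,5S,10R): cis-fused rings A/B with C1=C2, C8(OMe)2, C4 and C5 methyls cis to the C10 oxygen; C1 and O–C10 bonded to C5′ and C6′ of the aryl ring (1′-acetyl, 2′-OMOM, 4′-OMe) | CC(=O)c1c(OCOC)cc(OC)c2c1O[C@]13CC(OC)(OC)CC[C@@]1(C)[C@H](C)CC=C23 | intermediate
14 | saturated tetracyclic dimethyl ketal (1R,4R,5S,10S): as 13 with C1–H α and the aryl bond β (cis-fused dihydrobenzofuran) | CC(=O)c1c(OCOC)cc(OC)c2c1O[C@]13CC(OC)(OC)CC[C@@]1(C)[C@H](C)CC[C@H]23 | intermediate
15 | tetracyclic C8 ketone (1R,4R,5S,10S): as 14 with C8=O | CC(=O)c1c(OCOC)cc(OC)c2c1O[C@]13CC(=O)CC[C@@]1(C)[C@H](C)CC[C@H]23 | intermediate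
16 | tetracyclic enone (1R,4R,5R,10S): as 15 with C6=C7 | CC(=O)c1c(OCOC)cc(OC)c2c1O[C@]13CC(=O)C=C[C@@]1(C)[C@H](C)CC[C@H]23 | intermediate
17 | allylic alcohol (1R,4R,5R,8R,10S): as 16 with C8–OH α (trans to the C5 methyl) | CC(=O)c1c(OCOC)cc(OC)c2c1O[C@]13C[C@@H](O)C=C[C@@]1(C)[C@H](C)CC[C@H]23 | intermediate
18 | cyclopropyl carbinol (1R,4R,5R,6S,7R,8R,10S): as 17 with the C6–C7–C11(Me)2 cyclopropane on the α-face, cis to the C8 hydroxyl | CC(=O)c1c(OCOC)cc(OC)c2c1O[C@]13C[C@@H](O)[C@@H]4[C@@H](C4(C)C)[C@@]1(C)[C@H](C)CC[C@H]23 | intermediate
19 | 4-methoxybenzaldehyde | COc1ccc(C=O)cc1 | starting material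
20 | aldol adduct of 18 and 19 (β-hydroxy ketone, both carbinol epimers) | COc1ccc(C(O)CC(=O)c2c(OCOC)cc(OC)c3c2O[C@]24C[C@@H](O)[C@@H]5[C@@H](C5(C)C)[C@@]2(C)[C@H](C)CC[C@H]34)cc1 | intermediate
21 | MOM-protected (E)-chalcone with C8–OH α (1R,4R,5R,6S,7R,8R,10S) | COc1ccc(/C=C/C(=O)c2c(OCOC)cc(OC)c3c2O[C@]24C[C@@H](O)[C@@H]5[C@@H](C5(C)C)[C@@]2(C)[C@H](C)CC[C@H]34)cc1 | intermediate
22 | MOM-protected (E)-chalcone C8 ketone with C9H2 (1R,4R,5R,6S,7R,10S) | COc1ccc(/C=C/C(=O)c2c(OCOC)cc(OC)c3c2O[C@]24CC(=O)[C@@H]5[C@@H](C5(C)C)[C@@]2(C)[C@H](C)CC[C@H]34)cc1 | intermediate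
23 | MOM-protected (E)-chalcone 8,9-dione (1R,4R,5R,6S,7R,10S) | COc1ccc(/C=C/C(=O)c2c(OCOC)cc(OC)c3c2O[C@]24C(=O)C(=O)[C@@H]5[C@@H](C5(C)C)[C@@]2(C)[C@H](C)CC[C@H]34)cc1 | intermediate
24 | CNP0121765.1 (1R,4R,5R,6S,7R,10S) | COc1ccc(/C=C/C(=O)c2c(O)cc(OC)c3c2O[C@]24C(=O)C(=O)[C@@H]5[C@@H](C5(C)C)[C@@]2(C)[C@H](C)CC[C@H]34)cc1 | target

## Step count and least certain steps

Total: 17 steps. Longest linear sequence: 15 steps (steps 1–3 and 6–17, from 1 to 24); the aryl branch (steps 4–5) joins at step 6.

**Step 8 (Proposed new method).** The most likely failures are further oxidation of the electron-rich styrene as it forms, anodic methoxylation of the arene or methanol capture at C1 instead of proton loss, and closure through any internal enol ether isomer carried over from step 7. The acetyl group may also raise the oxidation potential enough to slow the coupling. Fallback with known chemistry, from 12 to 15: hydrolytic bromination of the enol ether (NBS, THF/H2O, −78 °C) would give the bromomethyl ketone F1. Bu3SnH/AIBN in benzene at 80 °C would generate the electrophilic C9 α-keto radical, which should close 6-exo onto the electron-rich benzofuran carbon C10. The resulting tertiary benzylic C1 radical would take hydrogen from the stannane on the face away from the C5 methyl. This rejoins the route at 15 and bypasses steps 8–10.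

**Step 13.** The carbenoid must be delivered to the concave face of a cis-fused bicycle next to a quaternary carbon. Slow transfer would let the carbenoid decompose or let undirected attack on the β-face compete. Fallback, from 16 to 18: DBU (1.0 equiv) and TBSCl in CH2Cl2 at 0 °C would open the dihydrofuran by E1cB loss of the phenoxide and silylate it, giving the ring-opened cross-conjugated dienone silyl ether F2, in which C10 is trigonal and ring B flat. 2-Diazopropane should then add to C6=C7 from the face opposite the axial C5 methyl, as is usual for angularly methylated cross-conjugated dienones, to give pyrazoline F3. Photolysis at 350 nm would give the open cyclopropyl enone F4. Bu4NF buffered with AcOH would free the phenoxide, which recloses by 5-exo oxa-Michael addition at C10 to give the closed cyclopropyl ketone F5. NaBH4 reduction from the face opposite the gem-dimethyl bridge returns to 18. The base in the opening step must be kept stoichiometric and cold, because epimerisation at C1 of the open dienone is possible.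

**Step 6.** The risks are slow oxidative addition into an electron-rich bromide flanked by two oxygens, slow coupling with a hindered enolate, competing enolisation and arylation of the aryl methyl ketone, and loss of the MOM group during the acid closure. Fallback, from 6 and 9 to 10: 9 would be benzylated (BnBr, K2CO3, acetone) to the benzyl ether F6, and 6 converted with LiN(iPr)2/TMSCl into the silyl enol ether F7. Their coupling under fluoride activation (Pd(OAc)2, P(t-Bu)3, ZnF2, CsF, DMF, 80 °C) runs without free strong base and should give the α-aryl ketone benzyl ether F8. Hydrogenolysis (H2, Pd on carbon, EtOAc) frees the phenol and so gives 10, which is cyclodehydrated to 11 as in the main route.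

**Step 16.** Enolisation toward the neopentyl C9 may be sluggish at temperatures where selenous acid can strip the MOM group, cyclise the freed hydroxychalcone oxidatively, or promote loss of the C10 ether. Fallback, from 22 to 23: soft enolisation (TMSOTf, Et3N, CH2Cl2, −78 °C) can only go toward C9 and would give the silyl enol ether F9. Rubottom oxidation with dimethyldioxirane would give the 9-hydroxy ketone F10, and Dess–Martin oxidation would give 23.

**Step 12.** The facial preference rests on a conformational argument. Hydride delivery to the α-face would give the 8β-alcohol, which would direct the cyclopropanation of step 13 to the wrong face. Fallback, from 16 to 17: if the reduction gives the 8β-alcohol F11, Mitsunobu inversion with 4-nitrobenzoic acid (PPh3, DIAD, THF) would give the 8α 4-nitrobenzoate F12, and methanolysis (K2CO3, MeOH) would give 17.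

## Further compounds

F1 | step 8 | 1-[(6S,7R)-6-(4-bromo-3-oxobutyl)-1-methoxy-3-(methoxymethoxy)-6,7-dimethyl-6,7,8,9-tetrahydrodibenzo[b,d]furan-4-yl]ethan-1-one | CC(=O)c1c(OCOC)cc(OC)c2c1oc1c2CC[C@@H](C)[C@]1(C)CCC(=O)CBr
F2 | step 13 | ring-opened cross-conjugated dienone (C6=C7, C8=O, C9=C10) with the aryl group on C1 and the phenol as its TBS ether | CC(=O)c1c(OCOC)cc(OC)c([C@H]2CC[C@@H](C)[C@]3(C)C=CC(=O)C=C23)c1O[Si](C)(C)C(C)(C)C
F3 | step 13 | 1-pyrazoline from F2 and 2-diazopropane (CMe2 on C6, N=N on C7, α-face) | CC(=O)c1c(OCOC)cc(OC)c([C@H]2CC[C@@H](C)[C@]3(C)[C@H]4[C@H](N=NC4(C)C)C(=O)C=C23)c1O[Si](C)(C)C(C)(C)C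
F4 | step 13 | ring-opened cyclopropyl enone (α-cyclopropane on C6–C7, C8=O, C9=C10), aryl TBS ether | CC(=O)c1c(OCOC)cc(OC)c([C@H]2CC[C@@H](C)[C@]3(C)[C@H]4[C@H](C4(C)C)C(=O)C=C23)c1O[Si](C)(C)C(C)(C)C
F5 | step 13 | closed cyclopropyl C8 ketone with the aryl methyl ketone (1R,4R,5R,6S,7R,10S) | CC(=O)c1c(OCOC)cc(OC)c2c1O[C@]13CC(=O)[C@@H]4[C@@H](C4(C)C)[C@@]1(C)[C@H](C)CC[C@H]23
F6 | step 6 | 1-[2-(benzyloxy)-3-bromo-4-methoxy-6-(methoxymethoxy)phenyl]ethan-1-one | CC(=O)c1c(OCc2ccccc2)c(Br)c(OC)cc1OCOC
F7 | step 6 | {[(5R,6S)-6-(3,3-dimethoxybutyl)-5,6-dimethylcyclohex-1-en-1-yl]oxy}trimethylsilane | COC(C)(OC)CC[C@@]1(C)[C@H](C)CCC=C1O[Si](C)(C)C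
F8 | step 6 | (2S,3R)-6-[3-acetyl-2-(benzyloxy)-6-methoxy-4-(methoxymethoxy)phenyl]-2-(3,3-dimethoxybutyl)-2,3-dimethylcyclohexan-1-one | COC(C)(OC)CC[C@@]1(C)[C@H](C)CCC(c2c(OCc3ccccc3)c(C(C)=O)c(OCOC)cc2OC)C1=O
F9 | step 16 | C8 trimethylsilyl enol ether (C8=C9) of 22 | COc1ccc(/C=C/C(=O)c2c(OCOC)cc(OC)c3c2O[C@]24C=C(O[Si](C)(C)C)[C@@H]5[C@@H](C5(C)C)[C@@]2(C)[C@H](C)CC[C@H]34)cc1
F10 | step 16 | 9-hydroxy C8 ketone derived from 22 (both C9 epimers) | COc1ccc(/C=C/C(=O)c2c(OCOC)cc(OC)c3c2O[C@]24C(O)C(=O)[C@@H]5[C@@H](C5(C)C)[C@@]2(C)[C@H](C)CC[C@H]34)cc1
F11 | step 12 | 8β-allylic alcohol, C8 epimer of 17 | CC(=O)c1c(OCOC)cc(OC)c2c1O[C@]13C[C@H](O)C=C[C@@]1(C)[C@H](C)CC[C@H]23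
F12 | step 12 | 8α 4-nitrobenzoate of 17 | CC(=O)c1c(OCOC)cc(OC)c2c1O[C@]13C[C@@H](OC(=O)c4ccc(cc4)[N+](=O)[O-])C=C[C@@]1(C)[C@H](C)CC[C@H]23
A1 | alternative 1 | dihydrobenzofuran-fused 2,2-dimethylcyclohept-3-enone (seven-membered ring C5–C6=C7–C11–C8–C9–C10) | CC(=O)c1c(O)cc(OC)c2c1O[C@]13CC(=O)C(C)(C)C=C[C@@]1(C)[C@H](C)CC[C@H]23
A2 | alternative 1 | cyclopropyl ketone with C9 methylene | CC(=O)c1c(O)cc(OC)c2c1O[C@]13CC(=O)[C@@H]4[C@@H](C4(C)C)[C@@]1(C)[C@H](C)CC[C@H]23
A3 | alternative 2 | 3-aryloxy-4-methylcatechol carrying the (E,E)-pentadienyl chain | Cc1ccc(O)c(O)c1Oc1c(C(C)=O)c(OCOC)cc(OC)c1/C=C/C=C/C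
A4 | alternative 2 | 3-aryloxy-4-methyl-o-benzoquinone | CC1=C(Oc2c(C(C)=O)c(OCOC)cc(OC)c2/C=C/C=C/C)C(=O)C(=O)C=C1
A5 | alternative 2 | tetracyclic enedione with C2=C3 and C6=C7 | CC(=O)c1c(OCOC)cc(OC)c2c1O[C@]13C(=O)C(=O)C=C[C@@]1(C)[C@H](C)C=C[C@H]23
A6 | alternative 3 | (4R)-3,4-dimethylcyclohexane-1,2-dione | C[C@@H]1CCC(=O)C(=O)C1C
A7 | alternative 3 | 1-(3,3-dimethylcycloprop-1-en-1-yl)ethan-1-one | CC(=O)C1=CC1(C)C
A8 | alternative 3 | C10-hydroxy C1,C8-diketone with rings A and B and the cyclopropane | O[C@]12CC(=O)[C@@H]3[C@@H](C3(C)C)[C@@]1(C)[C@H](C)CCC2=O
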